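**Retrosynthetic overview**
1. Late stage: free O6, oxidise the isopropenyl CH3 to the enal with SeO2, and place the angelate on O9 of a bicyclic hydroxy-lactone.
2. Key cut: C8–C9 (reductive aldehyde–aldehyde coupling) and O8–C12 (lactone) are cut together, leading back to an acyclic dialdehyde acrylate. The cyclohexane (ring A) closes first and the lactone (ring B) follows in the same flask.
3. C6–C7: indium allylation of an α-isopropenyl aldehyde with a Morita–Baylis–Hillman-derived allyl bromide that carries C7, C8 and C11–C13.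
4. C5–C10: an enantioselective boron Ireland–Claisen rearrangement of an achiral prenol-derived ester sets the quaternary/tertiary pair.
5. Building blocks: prenol, senecioyl chloride, glyoxal dimethyl acetal, methyl acrylate, angelic acid.

Atom labels (elemanolide positions):
- C10 is the quaternary carbon, with CH3 = C14 and vinyl = C1/C2.
- C5 bears C4(=C3H2)–C15.
- C6 bears OH.
- C7 bears C11(=C13H2)–C12(=O).
- C8 bears the lactone O.
- C9 bears the angelate.

Assumption: the (R,R)-configured boron controller is taken to deliver the (2S,3S)-acid 9. If its sense proves opposite, the equally available (S,S)-controller is used and nothing else changes.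

**Step 1**
Reactants: 1 3-methylbut-2-en-1-ol (prenol); 2 3-methylbut-2-enoyl chloride (senecioyl chloride)
Product: 4 3-methylbut-2-en-1-yl 3-methylbut-3-enoate, via isopropenylketene 3 (not isolated)
Conditions: Et3N (2.2 equiv), CH2Cl2, −78 °C to 0 °C
Reagents that add atoms: none
Why: Et3N dehydrochlorinates the acid chloride at a γ-methyl to vinylketene 3 and prenol adds to it with α-protonation, so this deconjugative esterification (ketene acylation) gives the β,γ-unsaturated ester needed for clean α-enolisation later, and no stereocentre is formed.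

**Step 2**
Reactants: 4 3-methylbut-2-en-1-yl 3-methylbut-3-enoate
Product: 5 (2E)-4-hydroxy-3-methylbut-2-en-1-yl 3-methylbut-3-enoate
Conditions: SeO2 (0.4 equiv), tBuOOH (2.5 equiv), salicylic acid (0.1 equiv), CH2Cl2, 0 °C to rt
Reagents that add atoms: tert-butyl hydroperoxide, CC(C)(C)OO
Why: Selenium dioxide allylic oxidation (ene reaction, then [2,3]-sigmatropic shift) attacks the trisubstituted alkene faster than the 1,1-disubstituted one and oxidises the methyl trans to the chain, which fixes the E geometry that the chair of step 4 translates into C10.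

**Step 3**
Reactants: 5 (2E)-4-hydroxy-3-methylbut-2-en-1-yl 3-methylbut-3-enoate
Product: 6 (2E)-3-methyl-4-[(triethylsilyl)oxy]but-2-en-1-yl 3-methylbut-3-enoate
Conditions: Et3SiCl, imidazole, CH2Cl2, 0 °C
Reagents that add atoms: chlorotriethylsilane, CC[Si](Cl)(CC)CC
Why: Standard silyl ether formation masks the primary alcohol (future C9) so that it cannot bind the boron reagent of step 4, and no stereocentre is touched.

**Step 4**
Reactants: 6 (2E)-3-methyl-4-[(triethylsilyl)oxy]but-2-en-1-yl 3-methylbut-3-enoate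
Product: 9 (2S,3S)-3-methyl-2-(prop-1-en-2-yl)-3-{[(triethylsilyl)oxy]methyl}pent-4-enoic acid, via boron ketene acetal 7 (not isolated), via acyloxyborane 8 (not isolated)
Conditions: (R,R)-2-bromo-4,5-diphenyl-1,3-bis{[3,5-bis(trifluoromethyl)phenyl]sulfonyl}-1,3,2-diazaborolidine (made from the bis-sulfonamide and BBr3, CH2Cl2), Et3N, toluene–hexane, −78 °C then −20 °C, 48 h; aqueous work-up
Reagents that add atoms: none
Why: Enantioselective boron-mediated Ireland–Claisen rearrangement, in which soft enolisation in the non-polar medium gives 7 with the isopropenyl group cis to the allyloxy oxygen, the [3,3] shift runs through a chair where the E-alkene holds CH2OTES equatorial and CH3 axial (fixing C5/C10 with isopropenyl and vinyl syn along the C6–C5–C10–C9 zigzag), and the C2-symmetric sulfonamide ligand on boron selects the enolate face and hence the absolute configuration.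

**Step 5**
Reactants: 9 (2S,3S)-acid
Product: 11 (2S,3S)-3-methyl-2-(prop-1-en-2-yl)-3-{[(triethylsilyl)oxy]methyl}pent-4-enal, via acyl imidazolide 10 (not isolated)
Conditions: 1,1′-carbonyldiimidazole, THF, rt; then iBu2AlH, −78 °C; aqueous work-up
Reagents that add atoms: none
Why: One-pot activation and partial reduction, in which the tetrahedral aluminium adduct of the acyl imidazolide survives at −78 °C and collapses to the aldehyde only on work-up, and the cold non-basic medium leaves the epimerisable, deconjugated C5 centre intact.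

**Step 6**
Reactants: 12 2,2-dimethoxyacetaldehyde; 13 methyl acrylate
Product: 14 methyl 3-hydroxy-4,4-dimethoxy-2-methylidenebutanoate (racemic)
Conditions: DABCO (0.5 equiv), 1,4-dioxane–H2O 1:1, rt
Reagents that add atoms: none
Why: Morita–Baylis–Hillman reaction, in which the DABCO–acrylate zwitterion adds to the activated α,α-dialkoxy aldehyde, and the racemic carbinol centre is erased in step 7.

**Step 7**
Reactants: 14 methyl 3-hydroxy-4,4-dimethoxy-2-methylidenebutanoate
Product: 15 methyl (2Z)-2-(bromomethyl)-4,4-dimethoxybut-2-enoate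
Conditions: NBS, Me2S, CH2Cl2, 0 °C to rt
Reagents that add atoms: N-bromosuccinimide, O=C1CCC(=O)N1Br
Why: Corey–Kim-type activation of the allylic alcohol followed by SN2′ attack of bromide gives the rearranged primary bromide, with the acetal arm cis to CH2Br (Z), the favoured trisubstituted enoate geometry.

**Step 8**
Reactants: 11 (2S,3S)-aldehyde; 15 (Z)-allyl bromide
Product: 18 methyl (3S,4S,5S,6S)-3-(dimethoxymethyl)-6-methyl-2-methylidene-5-(prop-1-en-2-yl)-4-[(triethylsilyl)oxy]-6-{[(triethylsilyl)oxy]methyl}oct-7-enoate, via allylindium reagent 16 (not isolated), via indium alkoxide 17 (not isolated)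
Conditions: In powder, THF, rt, sonication; then 2,6-lutidine, Et3SiOTf (1.2 equiv), −78 °C
Reagents that add atoms: triethylsilyl trifluoromethanesulfonate, CC[Si](CC)(CC)OS(=O)(=O)C(F)(F)F
Why: Barbier-type indium allylation through the γ-carbon in a closed chair whose Z-placed acetal arm sits axial (6,7-syn adduct), while avoiding the syn-pentane clash with that arm turns H5 inward and keeps quaternary C10 anti to the incoming carbon (anti-Felkin, 5,6-anti), which sets C6 and C7 as needed before the alkoxide is capped as a TES ether so that it cannot lactonise.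

**Step 9**
Reactants: 18 bis-TES ether
Product: 19 methyl (3S,4S,5S,6S)-3-(dimethoxymethyl)-6-formyl-6-methyl-2-methylidene-5-(prop-1-en-2-yl)-4-[(triethylsilyl)oxy]oct-7-enoate
Conditions: (COCl)2, DMSO, CH2Cl2, −78 °C to −40 °C; Et3N, −78 °C to 0 °C
Reagents that add atoms: none
Why: Swern oxidation applied directly to the silyl ether, in which the chlorosulfonium salt exchanges only with the exposed primary O–SiEt3 group and base-induced collapse gives the non-enolisable C9 aldehyde, while the buried secondary TES ether, the acetal and the acrylate are untouched.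

**Step 10**
Reactants: 19 formyl acetal
Product: 21 methyl (3S,4S,5S,6S)-3,6-diformyl-6-methyl-2-methylidene-5-(prop-1-en-2-yl)-4-[(triethylsilyl)oxy]oct-7-enoate, via lutidinium salt 20 (not isolated)
Conditions: Et3SiOTf (2 equiv), 2,6-lutidine (3 equiv), CH2Cl2, 0 °C; then H2O; used at once
Reagents that add atoms: water, O
Why: Acetal cleavage under weakly basic conditions (silyl triflate–pyridine base method), in which Et3SiOTf ionises the aldehyde-derived acetal, 2,6-lutidine traps the oxocarbenium ion as 20 and water releases the aldehyde, so the acid- and base-sensitive C7 centre, the TES ether and the C9 aldehyde survive.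

**Step 11 (key step)**
Reactants: 21 dialdehyde ester
Product: 23 (3aR,4S,5S,6S,7S,7aR)-6-ethenyl-7-hydroxy-6-methyl-3-methylidene-5-(prop-1-en-2-yl)-4-[(triethylsilyl)oxy]hexahydro-1-benzofuran-2(3H)-one, via cis-diol ester 22 (not isolated)
Conditions: 21 added over 2 h to SmI2 (2.3 equiv) in THF (final 3 mM), −78 °C, then 0 °C; pH 7 buffer
Reagents that add atoms: none
Why: Proposed new method: SmI2 reduces the less hindered C8 aldehyde to a ketyl that is held together with the C9 aldehyde on trivalent samarium and couples in a chair carrying the carbon arms at C5 and C7 and the C10 vinyl group equatorial, so the chelated cis-diolate forms with O8 equatorial and O9 axial (an axial O8 would face both the C10 methyl and O6), and the O8 alkoxide then closes the trans-fused lactone on the methyl ester because O6 is silylated and O9 cannot reach; the closest known reaction types are the SmI2 pinacol cyclisation of 1,6-dialdehydes to cis-cyclohexane-1,2-diols and the alkoxide lactonisation that ends SmI2 ketyl–acrylate couplings, and high dilution without proton source or HMPA keeps bimolecular ketyl–acrylate addition slower than ring closure.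

**Step 12**
Reactants: 23 hydroxy lactone; 24 (2Z)-2-methylbut-2-enoic acid (angelic acid)
Product: 26 (3aR,4S,5S,6S,7S,7aR)-6-ethenyl-6-methyl-3-methylidene-2-oxo-5-(prop-1-en-2-yl)-4-[(triethylsilyl)oxy]octahydro-1-benzofuran-7-yl (2Z)-2-methylbut-2-enoate, via mixed anhydride 25 (not isolated)
Conditions: 24, 2,4,6-trichlorobenzoyl chloride, Et3N, toluene, rt; then 23, 75 °C
Reagents that add atoms: none
Why: Yamaguchi-type mixed-anhydride esterification without a nucleophilic catalyst, in which the only free hydroxyl (axial, neopentyl O9) attacks the angeloyl carbonyl of 25, and omitting DMAP avoids the addition–elimination path that turns angelates into tiglates, so the Z geometry and all ring stereocentres are kept.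

**Step 13**
Reactants: 26 angelate
Product: 28 target, (3aS,4S,5R,6S,7S,7aR)-6-ethenyl-4-hydroxy-6-methyl-3-methylidene-2-oxo-5-(3-oxoprop-1-en-2-yl)octahydro-1-benzofuran-7-yl (2Z)-2-methylbut-2-enoate, via silylated enal 27 (not isolated)
Conditions: SeO2 (1.5 equiv), 1,4-dioxane, 70 °C; cool to 0 °C, HF·pyridine
Reagents that add atoms: selenium dioxide, O=[Se]=O
Why: Selenium dioxide allylic oxidation followed by fluoride desilylation in the same flask, in which the isopropenyl group is the only electron-rich alkene with an allylic CH3 (the vinyl group has no allylic hydrogen and the acrylate and angelate alkenes are electron-poor), so C15 goes to the enal, and HF·pyridine then frees O6 under acidic conditions that do not trigger translactonisation.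

**Compound list**
1 | 3-methylbut-2-en-1-ol (prenol) | CC(C)=CCO | starting material
2 | 3-methylbut-2-enoyl chloride | CC(C)=CC(=O)Cl | starting material
3 | isopropenylketene (3-methylbuta-1,3-dien-1-one) | C=C(C)C=C=O | intermediate
4 | 3-methylbut-2-en-1-yl 3-methylbut-3-enoate | C=C(C)CC(=O)OCC=C(C)C | intermediate
5 | (2E)-4-hydroxy-3-methylbut-2-en-1-yl 3-methylbut-3-enoate | C=C(C)CC(=O)OC/C=C(\C)CO | intermediate
6 | (2E)-3-methyl-4-[(triethylsilyl)oxy]but-2-en-1-yl 3-methylbut-3-enoate | C=C(C)CC(=O)OC/C=C(\C)CO[Si](CC)(CC)CC | intermediate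
7 | boron ketene acetal of 6 (isopropenyl cis to allyloxy O, (R,R)-diazaborolidinyl on the other O) | C=C(C)/C=C(\OC/C=C(\C)CO[Si](CC)(CC)CC)OB1N(S(=O)(=O)c2cc(C(F)(F)F)cc(C(F)(F)F)c2)[C@H](c2ccccc2)[C@@H](c2ccccc2)N1S(=O)(=O)c1cc(C(F)(F)F)cc(C(F)(F)F)c1 | intermediate
8 | acyloxyborane of acid 9 | O=C(OB1N(S(=O)(=O)c2cc(C(F)(F)F)cc(C(F)(F)F)c2)[C@H](c2ccccc2)[C@@H](c2ccccc2)N1S(=O)(=O)c1cc(C(F)(F)F)cc(C(F)(F)F)c1)[C@@H](C(C)=C)[C@](C)(C=C)CO[Si](CC)(CC)CC | intermediate
9 | (2S,3S)-3-methyl-2-(prop-1-en-2-yl)-3-{[(triethylsilyl)oxy]methyl}pent-4-enoic acid | OC(=O)[C@@H](C(C)=C)[C@](C)(C=C)CO[Si](CC)(CC)CC | intermediate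
10 | acyl imidazolide of 9 | O=C(n1ccnc1)[C@@H](C(C)=C)[C@](C)(C=C)CO[Si](CC)(CC)CC | intermediate
11 | (2S,3S)-3-methyl-2-(prop-1-en-2-yl)-3-{[(triethylsilyl)oxy]methyl}pent-4-enal | O=C[C@@H](C(C)=C)[C@](C)(C=C)CO[Si](CC)(CC)CC | intermediate
12 | 2,2-dimethoxyacetaldehyde | COC(OC)C=O | starting material
13 | methyl acrylate | C=CC(=O)OC | starting material
14 | methyl 3-hydroxy-4,4-dimethoxy-2-methylidenebutanoate (racemic) | C=C(C(=O)OC)C(O)C(OC)OC | intermediate
15 | methyl (2Z)-2-(bromomethyl)-4,4-dimethoxybut-2-enoate | COC(=O)/C(CBr)=C/C(OC)OC | intermediate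
16 | allylindium reagent from 15 (sesquibromide, drawn as its RInBr2 component) | COC(=O)/C(C[In](Br)Br)=C/C(OC)OC | intermediate
17 | indium alkoxide of the (3S,4S,5S,6S)-4-hydroxy ester | COC(=O)C(=C)[C@H](C(OC)OC)[C@@H](O[In](Br)Br)[C@@H](C(C)=C)[C@](C)(C=C)CO[Si](CC)(CC)CC | intermediate
18 | methyl (3S,4S,5S,6S)-3-(dimethoxymethyl)-6-methyl-2-methylidene-5-(prop-1-en-2-yl)-4-[(triethylsilyl)oxy]-6-{[(triethylsilyl)oxy]methyl}oct-7-enoate | COC(=O)C(=C)[C@H](C(OC)OC)[C@@H](O[Si](CC)(CC)CC)[C@@H](C(C)=C)[C@](C)(C=C)CO[Si](CC)(CC)CC | intermediate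
19 | methyl (3S,4S,5S,6S)-3-(dimethoxymethyl)-6-formyl-6-methyl-2-methylidene-5-(prop-1-en-2-yl)-4-[(triethylsilyl)oxy]oct-7-enoate | COC(=O)C(=C)[C@H](C(OC)OC)[C@@H](O[Si](CC)(CC)CC)[C@@H](C(C)=C)[C@](C)(C=C)C=O | intermediate
20 | α-methoxy 2,6-lutidinium triflate at C8 of 19 | COC(=O)C(=C)[C@H](C(OC)[n+]1c(C)cccc1C)[C@@H](O[Si](CC)(CC)CC)[C@@H](C(C)=C)[C@](C)(C=C)C=O.[O-]S(=O)(=O)C(F)(F)F | intermediate
21 | methyl (3S,4S,5S,6S)-3,6-diformyl-6-methyl-2-methylidene-5-(prop-1-en-2-yl)-4-[(triethylsilyl)oxy]oct-7-enoate | COC(=O)C(=C)[C@H](C=O)[C@@H](O[Si](CC)(CC)CC)[C@@H](C(C)=C)[C@](C)(C=C)C=O | intermediate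
22 | methyl 2-[(1R,2R,3S,4S,5S,6S)-4-ethenyl-2,3-dihydroxy-4-methyl-5-(prop-1-en-2-yl)-6-[(triethylsilyl)oxy]cyclohexyl]prop-2-enoate (present as its samarium diolate) | C=C[C@]1(C)[C@H](O)[C@H](O)[C@@H](C(=C)C(=O)OC)[C@@H](O[Si](CC)(CC)CC)[C@H]1C(C)=C | intermediate
23 | (3aR,4S,5S,6S,7S,7aR)-6-ethenyl-7-hydroxy-6-methyl-3-methylidene-5-(prop-1-en-2-yl)-4-[(triethylsilyl)oxy]hexahydro-1-benzofuran-2(3H)-one | C=C[C@]1(C)[C@H](O)[C@@H]2OC(=O)C(=C)[C@H]2[C@@H](O[Si](CC)(CC)CC)[C@H]1C(C)=C | intermediate
24 | (2Z)-2-methylbut-2-enoic acid (angelic acid) | C/C=C(/C)C(=O)O | starting material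
25 | angelic 2,4,6-trichlorobenzoic anhydride | C/C=C(/C)C(=O)OC(=O)c1c(Cl)cc(Cl)cc1Cl | intermediate
26 | (3aR,4S,5S,6S,7S,7aR)-6-ethenyl-6-methyl-3-methylidene-2-oxo-5-(prop-1-en-2-yl)-4-[(triethylsilyl)oxy]octahydro-1-benzofuran-7-yl (2Z)-2-methylbut-2-enoate | C=C[C@]1(C)[C@H](OC(=O)/C(C)=C\C)[C@@H]2OC(=O)C(=C)[C@H]2[C@@H](O[Si](CC)(CC)CC)[C@H]1C(C)=C | intermediate
27 | (3aR,4S,5R,6S,7S,7aR)-6-ethenyl-6-methyl-3-methylidene-2-oxo-5-(3-oxoprop-1-en-2-yl)-4-[(triethylsilyl)oxy]octahydro-1-benzofuran-7-yl (2Z)-2-methylbut-2-enoate | C=C[C@]1(C)[C@H](OC(=O)/C(C)=C\C)[C@@H]2OC(=O)C(=C)[C@H]2[C@@H](O[Si](CC)(CC)CC)[C@H]1C(=C)C=O | intermediate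
28 | (3aS,4S,5R,6S,7S,7aR)-6-ethenyl-4-hydroxy-6-methyl-3-methylidene-2-oxo-5-(3-oxoprop-1-en-2-yl)octahydro-1-benzofuran-7-yl (2Z)-2-methylbut-2-enoate | C=C[C@]1(C)[C@H](OC(=O)/C(C)=C\C)[C@@H]2OC(=O)C(=C)[C@H]2[C@@H](O)[C@H]1C(=C)C=O | target

**Totals**
Total step count: 13. Longest linear sequence: 11 steps (1–5, then 8–13).

**Steps most likely to fail, with fallbacks**

The riskiest step is step 11, because the ketyl may be captured by the free acrylate of another molecule, or SmI2 may reduce the product methylene lactone. The fallback removes the radical acceptor first and sets out from 19.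
- Conjugate addition of thiophenol (cat. Et3N, CH2Cl2) gives the β-phenylthio ester F1.
- Hydrolysis of the acetal on oxalic acid-doped wet silica gel gives the phenylthio dialdehyde F2.
- The SmI2 closure, now free of any trap, gives the phenylthiomethyl lactone F3.
- mCPBA at −78 °C gives the sulfoxide F4.
- Thermal syn-elimination of F4 in toluene at 90 °C restores the methylene group and returns to the route at 23.

Second is step 8, because the allylindium species can equilibrate and the anti-Felkin facial preference at the crowded aldehyde is not secured. The fallback uses a configurationally fixed allylboron reagent. It sets out from 14 together with 11.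
- Acetylation of 14 (Ac2O, pyridine) gives the Morita–Baylis–Hillman acetate F5.
- CuCl/KOtBu-catalysed SN2′ borylation of F5 with B2pin2 gives the (Z)-allylboronate F6.
- Warming F6 with 11 in toluene at 50 °C passes through a rigid closed chair and gives the borate ester F7.
- Triethanolamine work-up gives the free alcohol F8.
- Et3SiOTf/2,6-lutidine at −78 °C converts F8 and returns to the route at 18.

Third is step 12, because the axial neopentyl O9 may be too hindered for the bulky Z-acid without a nucleophilic catalyst. The fallback builds the angelate on the oxygen and sets out from 23.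
- DCC/DMAP coupling with 2-[bis(2,2,2-trifluoroethoxy)phosphoryl]propanoic acid gives the phosphonopropionate ester F9; this saturated acid cannot isomerise, so DMAP is allowed.
- Still–Gennari olefination with acetaldehyde (KN(SiMe3)2, 18-crown-6, THF, −78 °C) forms the Z-alkene and returns to the route at 26.

**Further compounds**
F1 | step 11 | thiophenol adduct of 19 (C11 epimers) | COC(=O)C(CSc1ccccc1)[C@H](C(OC)OC)[C@@H](O[Si](CC)(CC)CC)[C@@H](C(C)=C)[C@](C)(C=C)C=O
F2 | step 11 | phenylthio dialdehyde | COC(=O)C(CSc1ccccc1)[C@H](C=O)[C@@H](O[Si](CC)(CC)CC)[C@@H](C(C)=C)[C@](C)(C=C)C=O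
F3 | step 11 | phenylthiomethyl lactone | C=C[C@]1(C)[C@H](O)[C@@H]2OC(=O)C(CSc3ccccc3)[C@H]2[C@@H](O[Si](CC)(CC)CC)[C@H]1C(C)=C
F4 | step 11 | phenylsulfinylmethyl lactone | C=C[C@]1(C)[C@H](O)[C@@H]2OC(=O)C(CS(=O)c3ccccc3)[C@H]2[C@@H](O[Si](CC)(CC)CC)[C@H]1C(C)=C
F5 | step 8 | methyl 3-acetoxy-4,4-dimethoxy-2-methylidenebutanoate | C=C(C(=O)OC)C(OC(C)=O)C(OC)OC
F6 | step 8 | methyl (2E)-4,4-dimethoxy-2-[(4,4,5,5-tetramethyl-1,3,2-dioxaborolan-2-yl)methyl]but-2-enoate | COC(=O)/C(CB1OC(C)(C)C(C)(C)O1)=C/C(OC)OC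
F7 | step 8 | pinacol borate of the (3S,4S,5S,6S)-4-hydroxy ester | COC(=O)C(=C)[C@H](C(OC)OC)[C@@H](OB1OC(C)(C)C(C)(C)O1)[C@@H](C(C)=C)[C@](C)(C=C)CO[Si](CC)(CC)CC
F8 | step 8 | methyl (3S,4S,5S,6S)-3-(dimethoxymethyl)-4-hydroxy-6-methyl-2-methylidene-5-(prop-1-en-2-yl)-6-{[(triethylsilyl)oxy]methyl}oct-7-enoate | COC(=O)C(=C)[C@H](C(OC)OC)[C@@H](O)[C@@H](C(C)=C)[C@](C)(C=C)CO[Si](CC)(CC)CC
F9 | step 12 | 9-O-{2-[bis(2,2,2-trifluoroethoxy)phosphoryl]propanoyl} derivative of 23 | C=C[C@]1(C)[C@H](OC(=O)C(C)P(=O)(OCC(F)(F)F)OCC(F)(F)F)[C@@H]2OC(=O)C(=C)[C@H]2[C@@H](O[Si](CC)(CC)CC)[C@H]1C(C)=C
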